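**Plan**

- Retrosynthesis: the lactam N–H is traced back to an N-tosyl lactam (N–S cut), the C2 carbonyl and C3 methylene to a ring ynamide N1–C2≡C3 (loss of water), and the ring is then opened at C3–C4 by an alkyne–iminium (Mannich-type) cut into a C14 aldehyde and a linear N-tosyl ynamide of N-trimethylated spermine.
- Enabling feature: in the 17-membered 1,5,9,14-tetraazacycloheptadecan-2-one ring, N5(Me)–C4H(tridecyl)–C3H2–C2(=O)–N1 is a β-amino amide. C4 is therefore an aldehyde carbon bound to a secondary amine, and C3–C2–N1 is an acetamide that can be carried as a terminal ynamide, a neutral acetamide-enolate equivalent that tolerates free amines.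
- Forward: tri-Boc-spermine is tosylated at its free end, all three Boc groups are reduced to N-methyl, the new NHMe end is masked, the tosylamide is alkynylated, and fluoride unmasks both ends. One copper-catalysed aldehyde–alkyne–amine coupling then closes the only ring, brings in the C13 chain and sets the stereocentre; hydration and detosylation finish.
- Stereochemistry: the single centre (4R) is set in the ring closure by the chiral P,N ligand on copper (catalyst control); no later step touches C4.
- Helpers: tosyl (ynamide activation, removed in step 8), the alkyne oxidation pattern at C2–C3 (corrected by water in step 7), Teoc and TIPS (removed together in step 5).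

Key step: step 6

Remark: N1,N4,N9-tri-Boc-spermine is treated as a commercial starting material.

**Step 1**
Reactants: 1 N1,N4,N9-tri-Boc-spermine (free primary amine at one terminus, Boc on the two inner nitrogens and on the other terminal nitrogen); 2 p-toluenesulfonyl chloride
Product: 3 N1-tosyl-N4,N9,N12-tri-Boc-spermine
Conditions: Et3N, CH2Cl2, 0 °C to rt
Reagents that add atoms: p-toluenesulfonyl chloride 2, Cc1ccc(cc1)S(=O)(=O)Cl
Why: Sulfonamide formation at the only free amine, the three carbamate nitrogens being non-nucleophilic; the tosyl group later serves as the electron-withdrawing group of the ynamide.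

**Step 2**
Reactants: 3 N1-tosyl-N4,N9,N12-tri-Boc-spermine
Product: 4 N1-tosyl-N4,N9,N12-trimethylspermine, TsNH(CH2)3N(Me)(CH2)4N(Me)(CH2)3NHMe
Conditions: LiAlH4 (excess), THF, reflux; Na2SO4·10H2O quench
Reagents that add atoms: none
Why: Carbamate-to-N-methyl reduction turns each Boc group into an N-methyl group in one operation, while the tosylamide is shielded from hydride as its N-metalated anion.

**Step 3**
Reactants: 4 N1-tosyl-N4,N9,N12-trimethylspermine; 5 N-[2-(trimethylsilyl)ethoxycarbonyloxy]succinimide (Teoc-OSu)
Product: 6 N12-Teoc-N1-tosyl-N4,N9,N12-trimethylspermine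
Conditions: CH2Cl2, 0 °C to rt; aq. Na2CO3 wash
Reagents that add atoms: Teoc-OSu 5, C[Si](C)(C)CCOC(=O)ON1C(=O)CCC1=O
Why: Carbamate formation with an active carbonate at the only basic N–H (the secondary N-methylamine), the tosylamide N–H not being acylated without strong base; Teoc is chosen because fluoride removes it under conditions an ynamide tolerates.

**Step 4**
Reactants: 6 N12-Teoc-N1-tosyl-N4,N9,N12-trimethylspermine; 7 (bromoethynyl)triisopropylsilane
Product: 8 N1-[(triisopropylsilyl)ethynyl]-N12-Teoc-N1-tosyl-N4,N9,N12-trimethylspermine (silyl ynamide)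
Conditions: CuSO4·5H2O (cat.), 1,10-phenanthroline, K3PO4, toluene, 70 °C
Reagents that add atoms: (bromoethynyl)triisopropylsilane 7, CC(C)[Si](C#CBr)(C(C)C)C(C)C
Why: Copper-catalysed amidative cross-coupling of a sulfonamide N–H with an alkynyl bromide (ynamide synthesis), the tosylamide being the only N–H left and the TIPS group blocking alkyne homocoupling.

**Step 5**
Reactants: 8 silyl ynamide
Product: 9 N1-ethynyl-N1-tosyl-N4,N9,N12-trimethylspermine, HC≡C–N(Ts)(CH2)3N(Me)(CH2)4N(Me)(CH2)3NHMe
Conditions: Bu4NF, THF, 0 to 40 °C; used at once
Reagents that add atoms: none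
Why: Fluoride cleaves the alkynyl C–Si bond and triggers the β-elimination of the Teoc group, so both reactive ends are unveiled in one non-acidic operation that leaves the acid-sensitive ynamide intact.

**Step 6**
Reactants: 9 N1-ethynyl-N1-tosyl-N4,N9,N12-trimethylspermine; 10 tetradecanal
Product: 12 (4R)-5,9,14-trimethyl-1-(4-methylbenzenesulfonyl)-4-tridecyl-1,5,9,14-tetraazacycloheptadec-2-yne, via copper acetylide iminium ion 11 (not isolated)
Conditions: CuBr (10 mol %), (S)-Quinap (11 mol %), 4 Å molecular sieves, toluene, rt, air excluded; 9 added by syringe pump to catalyst and 10 (1.5 equiv), final concentration about 2 mM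
Reagents that add atoms: tetradecanal 10, CCCCCCCCCCCCCC=O
Why: Proposed new method: the only N–H amine of 9 (the terminal N-methylamine) condenses with tetradecanal to an iminium ion while CuBr and the amine base turn the terminal ynamide into a copper acetylide, and in 11 the acetylide carbon adds to the iminium carbon of the same molecule, forming the C3–C4 bond and the ring in one event. The closest known reaction type is the CuBr/Quinap-catalysed enantioselective three-component coupling of a secondary amine, an aliphatic aldehyde and a terminal alkyne, together with copper-catalysed additions of terminal ynamides to iminium-type electrophiles; new here are the macrocyclising mode and the ynamide partner in the asymmetric manifold. The 17-membered ring closes in a 17-endo-trig mode (the C=N+ bond lies inside the new ring), helped by the rigid linear N–C≡C–Cu unit, which cannot fold back on its own chain. The new stereocentre (4R) is set by catalyst control: the P,N-ligated copper acetylide should add to the Si face of the iminium carbon, the sense expected for (S)-Quinap with linear aliphatic aldehydes by analogy with the open-chain reaction. The step needs ring closure over oligomerisation, secured by slow addition so that each molecule of 9 is converted before it meets another, and reaction at one site only, secured because the two inner amines are tertiary and cannot form an iminium ion and the ynamide C–H is the only position copper metalates.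

**Step 7**
Reactants: 12 macrocyclic ynamide
Product: 13 (4R)-5,9,14-trimethyl-1-(4-methylbenzenesulfonyl)-4-tridecyl-1,5,9,14-tetraazacycloheptadecan-2-one
Conditions: TsOH·H2O (excess over the three amines), MeCN/H2O, 40 °C; NaHCO3 work-up
Reagents that add atoms: water, O
Why: Ynamide hydration, in which protonation at C3 gives a keteniminium ion that water captures at C2, fixes the regiochemistry, while the amines sit as ammonium ions and C4 is not involved, so its configuration should be kept.

**Step 8**
Reactants: 13 N-tosyl lactam
Product: 14 (4R)-5,9,14-trimethyl-4-tridecyl-1,5,9,14-tetraazacycloheptadecan-2-one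
Conditions: SmI2 (excess), THF, −78 to 0 °C; aq. NaHCO3
Reagents that add atoms: none
Why: Reductive desulfonylation of an N-acyl arenesulfonamide by single-electron transfer cleaves the N–S bond to the lactam N–H and leaves the tertiary amines and the C4 stereocentre untouched.

**Compound list**

1 | N1,N4,N9-tri-Boc-spermine | NCCCN(CCCCN(CCCNC(=O)OC(C)(C)C)C(=O)OC(C)(C)C)C(=O)OC(C)(C)C | starting material
2 | p-toluenesulfonyl chloride | Cc1ccc(cc1)S(=O)(=O)Cl | starting material
3 | N1-tosyl-N4,N9,N12-tri-Boc-spermine | Cc1ccc(cc1)S(=O)(=O)NCCCN(CCCCN(CCCNC(=O)OC(C)(C)C)C(=O)OC(C)(C)C)C(=O)OC(C)(C)C | intermediate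
4 | N1-tosyl-N4,N9,N12-trimethylspermine | Cc1ccc(cc1)S(=O)(=O)NCCCN(C)CCCCN(C)CCCNC | intermediate
5 | N-[2-(trimethylsilyl)ethoxycarbonyloxy]succinimide (Teoc-OSu) | C[Si](C)(C)CCOC(=O)ON1C(=O)CCC1=O | starting material
6 | N12-Teoc-N1-tosyl-N4,N9,N12-trimethylspermine | Cc1ccc(cc1)S(=O)(=O)NCCCN(C)CCCCN(C)CCCN(C)C(=O)OCC[Si](C)(C)C | intermediate
7 | (bromoethynyl)triisopropylsilane | CC(C)[Si](C#CBr)(C(C)C)C(C)C | starting material
8 | N1-[(triisopropylsilyl)ethynyl]-N12-Teoc-N1-tosyl-N4,N9,N12-trimethylspermine | Cc1ccc(cc1)S(=O)(=O)N(C#C[Si](C(C)C)(C(C)C)C(C)C)CCCN(C)CCCCN(C)CCCN(C)C(=O)OCC[Si](C)(C)C | intermediate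
9 | N1-ethynyl-N1-tosyl-N4,N9,N12-trimethylspermine | Cc1ccc(cc1)S(=O)(=O)N(C#C)CCCN(C)CCCCN(C)CCCNC | intermediate
10 | tetradecanal | CCCCCCCCCCCCCC=O | starting material
11 | N-methyl-N-tetradecylidene iminium ion of 9, as the monovalent-copper acetylide of the ynamide | CCCCCCCCCCCCCC=[N+](C)CCCN(C)CCCCN(C)CCCN(C#C[Cu])S(=O)(=O)c1ccc(C)cc1 | intermediate
12 | (4R)-5,9,14-trimethyl-1-(4-methylbenzenesulfonyl)-4-tridecyl-1,5,9,14-tetraazacycloheptadec-2-yne | CCCCCCCCCCCCC[C@@H]1C#CN(S(=O)(=O)c2ccc(C)cc2)CCCN(C)CCCCN(C)CCCN1C | intermediate
13 | (4R)-5,9,14-trimethyl-1-(4-methylbenzenesulfonyl)-4-tridecyl-1,5,9,14-tetraazacycloheptadecan-2-one | CCCCCCCCCCCCC[C@@H]1CC(=O)N(S(=O)(=O)c2ccc(C)cc2)CCCN(C)CCCCN(C)CCCN1C | intermediate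
14 | (4R)-5,9,14-trimethyl-4-tridecyl-1,5,9,14-tetraazacycloheptadecan-2-one | CCCCCCCCCCCCC[C@@H]1CC(=O)NCCCN(C)CCCCN(C)CCCN1C | target

**Totals**

Total step count: 8. Longest linear sequence: 8 steps (1 to 14).

**Steps most likely to fail**

1. Step 6. Intermolecular alkynylation may outrun ring closure (oligomers). Binding of copper by the polyamine chain may also open an unligated, non-selective pathway and lower the enantiomeric purity; if only the sense of induction were reversed, the antipodal ligand would be used. The fallback uses known chemistry, sets out from 4 (with 10) and comes back at 12. The open-chain three-component coupling of the secondary amine 4, aldehyde 10 and trimethylsilylacetylene under CuBr/(S)-Quinap in toluene should set the same R centre and give the silylated propargylamine F1. K2CO3 in MeOH then removes the silyl group to give the terminal alkyne F2. Bromination of the alkyne C–H with N-bromosuccinimide and catalytic AgNO3 in acetone, run on the tris(trifluoroacetate) salt so that the amines are shielded, gives the bromoalkyne F3. The ring is then closed at the N1–C2 bond by intramolecular copper-catalysed N-alkynylation of the tosylamide (CuSO4·5H2O, 1,10-phenanthroline, K3PO4, toluene, 70 °C, high dilution), the amidative coupling of step 4 in its macrocyclic-ynamide mode, which gives 12; steps 7 and 8 follow unchanged.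

2. Step 4. The basic tertiary amines may bind the copper catalyst or be alkylated by the bromoalkyne, so that the amidative coupling stalls. The fallback sets out from 6 and comes back at 9 by a metal-free alkynylation. Compound 6 with trichloroethylene and Cs2CO3 in DMF at 50 °C (dichloroacetylene formed in the flask, anti-addition of the sulfonamide anion) gives the (E)-N-(1,2-dichlorovinyl)sulfonamide F4. PhLi (2.2 equiv) in THF at −78 to −40 °C brings about chloride elimination and lithium–chlorine exchange, and a proton quench gives the Teoc-protected terminal ynamide F5. Bu4NF in THF then removes the Teoc group to give 9.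

3. Step 7. Protonation of the ynamide next to the ammonium centre may be slow, and prolonged heating in acid may bring hydrolytic opening of the N-acyl sulfonamide or loss of the β-amino group. The fallback sets out from 12 and comes back at 13 by hydration without strong acid. Compound 12 with excess acetic acid in CH2Cl2 at rt to 40 °C should undergo hydroacyloxylation to the α-acetoxy enamide F6, the reaction that underlies ynamide coupling reagents. n-Butylamine then takes the acetyl group by aminolysis and releases the enol, which tautomerises to 13.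

**Further compounds**

F1 | step 6 | (R)-4-methyl-N-[3-[methyl[4-[methyl[3-[methyl[1-(trimethylsilyl)hexadec-1-yn-3-yl]amino]propyl]amino]butyl]amino]propyl]benzenesulfonamide | CCCCCCCCCCCCC[C@H](C#C[Si](C)(C)C)N(C)CCCN(C)CCCCN(C)CCCNS(=O)(=O)c1ccc(C)cc1
F2 | step 6 | (R)-N-[3-[[4-[[3-[(hexadec-1-yn-3-yl)(methyl)amino]propyl](methyl)amino]butyl](methyl)amino]propyl]-4-methylbenzenesulfonamide | CCCCCCCCCCCCC[C@H](C#C)N(C)CCCN(C)CCCCN(C)CCCNS(=O)(=O)c1ccc(C)cc1
F3 | step 6 | (R)-N-[3-[[4-[[3-[(1-bromohexadec-1-yn-3-yl)(methyl)amino]propyl](methyl)amino]butyl](methyl)amino]propyl]-4-methylbenzenesulfonamide | CCCCCCCCCCCCC[C@H](C#CBr)N(C)CCCN(C)CCCCN(C)CCCNS(=O)(=O)c1ccc(C)cc1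
F4 | step 4 | N1-[(E)-1,2-dichlorovinyl]-N12-Teoc-N1-tosyl-N4,N9,N12-trimethylspermine | Cc1ccc(cc1)S(=O)(=O)N(/C(Cl)=C\Cl)CCCN(C)CCCCN(C)CCCN(C)C(=O)OCC[Si](C)(C)C
F5 | step 4 | N1-ethynyl-N12-Teoc-N1-tosyl-N4,N9,N12-trimethylspermine | Cc1ccc(cc1)S(=O)(=O)N(C#C)CCCN(C)CCCCN(C)CCCN(C)C(=O)OCC[Si](C)(C)C
F6 | step 7 | (4R)-5,9,14-trimethyl-1-(4-methylbenzenesulfonyl)-4-tridecyl-1,5,9,14-tetraazacycloheptadec-2-en-2-yl acetate (alkene geometry not defined) | CCCCCCCCCCCCC[C@@H]1C=C(OC(C)=O)N(S(=O)(=O)c2ccc(C)cc2)CCCN(C)CCCCN(C)CCCN1C
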